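**Plan**
1. Locants follow the target ring: C1 (tertiary OH and C7H2OBz), C2 (OAc), C3 (OBz), C4=C5, C6 (OH); β is the ring face carrying C7, α the opposite face.
2. Retrosynthesis: cut the O7–benzoyl bond, the C2–OAc bond (re-closing an α-oxirane C1–C2) and the C3–OBz bond (with inversion); tie C4=C5 up as a cyclopentadiene adduct; return C3 and C6 to ketones; cut the two oxirane C–O bonds; split the adduct into cyclopentadiene and 2-(silyloxymethyl)-1,4-benzoquinone.
3. Enabling feature: C3 and C6 are the carbonyl carbons of that quinone and C1=C2 and C4=C5 its two alkenes, so C4=C5 can be stored in a norbornene ring while the C1=C2 enedione is oxidised.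
4. Forward: arene → quinone → norbornene ring fused at C4/C5 → oxirane ring on C1–C2 → reduction at C3/C6 → norbornene ring removed → benzoate at C3 → acetate at C2 → benzoate at O7.
5. Stereochemistry: the catalysed cycloaddition fixes the absolute sense; the folded tricycle then admits peroxide and hydride only on the α face (oxirane α, hydroxyls β); the Mitsunobu step inverts C3 and acetate inverts C2.

Key step: step 4

Assumption: the (S)-configured oxazaborolidinium ion is taken to bind the C3 carbonyl and leave open the face of C4=C5 that leads to 6, as its α-C–H···O binding model predicts; if the adduct proves antipodal, the (R)-configured catalyst is used and nothing else changes.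

Step 1
Reactants: 1 2,5-dimethoxybenzyl alcohol; 2 tert-butyldimethylsilyl chloride
Product: 3 tert-butyl[(2,5-dimethoxyphenyl)methoxy]dimethylsilane
Conditions: imidazole, DMF, 0 °C to rt
Reagents that add atoms: tert-butyldimethylsilyl chloride, CC(C)(C)[Si](C)(C)Cl
Why: Imidazole-promoted O-silylation of a primary benzylic alcohol is routine and masks O7 through the oxidative, basic and thermal steps that follow; no stereocentre is formed.

Step 2
Reactants: 3 tert-butyl[(2,5-dimethoxyphenyl)methoxy]dimethylsilane
Product: 4 2-{[(tert-butyldimethylsilyl)oxy]methyl}-1,4-benzoquinone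
Conditions: (NH4)2Ce(NO3)6 (2.5 equiv), MeCN–H2O, 0 °C, short contact
Reagents that add atoms: water, O
Why: Oxidative demethylation of a 1,4-dimethoxyarene by tetravalent cerium (water attacks the arene radical cation at the methoxy-bearing carbons and methanol leaves) should give the quinone, the cold and brief exposure keeping the primary silyl ether intact.

Step 3
Reactants: 4 2-{[(tert-butyldimethylsilyl)oxy]methyl}-1,4-benzoquinone; 5 cyclopentadiene (freshly cracked from its commercial dimer)
Product: 6 (1R,4S,4aR,8aS)-6-{[(tert-butyldimethylsilyl)oxy]methyl}-1,4,4a,8a-tetrahydro-1,4-methanonaphthalene-5,8-dione (endo adduct across C4=C5; H4 and H5 cis and α, norbornene on the β face)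
Conditions: 20 mol % (S)-1-(2-methylphenyl)-3,3-diphenyltetrahydro-1H,3H-pyrrolo[1,2-c][1,3,2]oxazaborole (C24H24BNO) + HN(SO2CF3)2, CH2Cl2, −78 °C
Reagents that add atoms: cyclopentadiene, C1C=CC=C1
Why: Catalytic enantioselective Diels–Alder reaction: the chiral boron cation binds the more basic C3 carbonyl (conjugated with the alkyl-bearing C1=C2) at the lone pair next to C4–H and covers one face of the unsubstituted, more reactive C4=C5 bond, so the diene adds endo to the open face and C4, C5 and both bridgeheads are set together under catalyst control.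

Step 4
Reactants: 6 endo adduct; 7 hydrogen peroxide
Product: 8 α-oxirane of 6 across C1–C2 (oxirane oxygen on the convex face, syn to H4 and H5; CH2OSi arm β, towards the norbornene; both ketones retained)
Conditions: 30% aq. H2O2, Na2CO3, acetone–H2O, 0 °C
Reagents that add atoms: hydrogen peroxide, OO
Why: Weitz–Scheffer nucleophilic epoxidation of an enedione: hydroperoxide anion adds in conjugate fashion to the unsubstituted C2 of the C1=C2 bond and the resulting C1 enolate displaces hydroxide from the peroxide oxygen, forming first the C2–O and then the C1–O bond. The oxirane closes in the 3-exo-tet mode, the breaking O–O bond lying outside the new ring. Both new stereocentres, C1 and C2, are dictated by the folded endo tricycle: the norbornene unit covers the β (concave) face of the enedione ring, so the peroxide arrives on the α face, the side of H4 and H5, and the enolate can only close on that same face, giving the cis α-oxirane with C7 turned β. The closest known reaction is the alkaline hydrogen peroxide epoxidation of the parent cyclopentadiene–benzoquinone adduct. The step needs chemoselectivity for the electron-poor C1=C2 bond over the norbornene alkene, which a nucleophilic oxidant guarantees, and survival of the base-sensitive cis ring fusion at C4/C5, which carbonate at 0 °C and the fast epoxidation should secure.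

Step 5
Reactants: 8 tricyclic epoxy dione
Product: 9 tricyclic epoxy diol (C3–OH and C6–OH both β, on the norbornene side, trans to the α-oxirane)
Conditions: NaBH4, MeOH–CH2Cl2, −20 to 0 °C
Reagents that add atoms: none
Why: Borohydride 1,2-reduction of both ketones: hydride can reach C3 and C6 only from the convex α face because the norbornene bridge covers the β face, which places both new hydroxyls β and sets C3 and C6 by substrate control.

Step 6
Reactants: 9 tricyclic epoxy diol
Product: 10 (1S,2R,3S,6R)-1-{[(tert-butyldimethylsilyl)oxy]methyl}-1,2-epoxycyclohex-4-ene-3,6-diol (oxirane α, both hydroxyls β)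
Conditions: Ph2O, 240–250 °C, Ar, brief heating
Reagents that add atoms: none
Why: Retro-Diels–Alder reaction: loss of volatile cyclopentadiene drives the unmasking of C4=C5, and C1, C2, C3 and C6 are untouched because only C4 and C5 change hybridisation.

Step 7
Reactants: 10 epoxy diol; 11 benzoic acid
Product: 12 (1S,2R,3R,6R)-3-benzoyloxy-1-{[(tert-butyldimethylsilyl)oxy]methyl}-1,2-epoxycyclohex-4-en-6-ol (oxirane α, OBz α, OH β)
Conditions: PPh3, DIAD, BzOH (1.1 equiv each), THF, −20 to 0 °C
Reagents that add atoms: benzoic acid, OC(=O)c1ccccc1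
Why: Mitsunobu esterification: SN2 displacement of the oxyphosphonium at the allylic, unencumbered C3 inverts it from β-OH to α-OBz, while the C6 hydroxyl, flanked by the fully substituted C1 and its cis CH2OSi arm, should be too hindered to be activated or displaced.

Step 8
Reactants: 12 silyl ether benzoate
Product: 13 (1S,2R,3R,6R)-3-benzoyloxy-1,2-epoxy-1-(hydroxymethyl)cyclohex-4-en-6-ol
Conditions: HF·pyridine, pyridine, THF, 0 °C
Reagents that add atoms: none
Why: Fluoride-mediated cleavage of the primary silyl ether under buffered, non-basic conditions should free O7–H without opening the oxirane or moving the C3 benzoate.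

Step 9
Reactants: 13 epoxy diol benzoate; 14 acetic acid
Product: 15 (1S,2S,3R,6R)-2-acetoxy-3-benzoyloxy-1-(hydroxymethyl)cyclohex-4-ene-1,6-diol (1-OH α, 2-OAc β, 3-OBz α, 6-OH β)
Conditions: Ti(OCH(CH3)2)4 (1.5 equiv), AcOH (3 equiv), CH2Cl2, rt; aqueous work-up
Reagents that add atoms: acetic acid, CC(=O)O
Why: Titanium-mediated opening of a 2,3-epoxy alcohol by a carboxylic acid: the titanium alkoxide of O7 chelates the oxirane oxygen and steers acetate to the distal carbon C2 (C1 being fully substituted as well), and anti attack from the β face inverts C2 and leaves the C1 oxygen as the α tertiary hydroxyl.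

Step 10
Reactants: 15 triol acetate benzoate; 16 benzoyl chloride
Product: 17 (1S,2S,3R,6R)-2-acetoxy-3-benzoyloxy-1-[(benzoyloxy)methyl]cyclohex-4-ene-1,6-diol (target)
Conditions: BzCl (1.05 equiv), pyridine, CH2Cl2, −30 to 0 °C
Reagents that add atoms: benzoyl chloride, O=C(Cl)c1ccccc1
Why: Acylation with an acid chloride and pyridine at low temperature should select the primary O7–H over the hindered secondary C6 hydroxyl and the tertiary C1 hydroxyl, completing the target without touching a stereocentre.

**Compound list**
1 | 2,5-dimethoxybenzyl alcohol | COc1ccc(OC)c(CO)c1 | starting material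
2 | tert-butyldimethylsilyl chloride | CC(C)(C)[Si](C)(C)Cl | starting material
3 | tert-butyl[(2,5-dimethoxyphenyl)methoxy]dimethylsilane | COc1ccc(OC)c(CO[Si](C)(C)C(C)(C)C)c1 | intermediate
4 | 2-{[(tert-butyldimethylsilyl)oxy]methyl}-1,4-benzoquinone | CC(C)(C)[Si](C)(C)OCC1=CC(=O)C=CC1=O | intermediate
5 | cyclopentadiene | C1C=CC=C1 | starting material
6 | (1R,4S,4aR,8aS)-6-{[(tert-butyldimethylsilyl)oxy]methyl}-1,4,4a,8a-tetrahydro-1,4-methanonaphthalene-5,8-dione (endo) | CC(C)(C)[Si](C)(C)OCC1=CC(=O)[C@H]2[C@H]3C=C[C@H](C3)[C@H]2C1=O | intermediate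
7 | hydrogen peroxide | OO | starting material
8 | convex-face (α) C1–C2 oxirane of 6, CH2OSi β | CC(C)(C)[Si](C)(C)OC[C@@]12O[C@@H]1C(=O)[C@H]1[C@H]3C=C[C@H](C3)[C@H]1C2=O | intermediate
9 | tricyclic epoxy diol, 3-OH and 6-OH β (norbornene side), oxirane α | CC(C)(C)[Si](C)(C)OC[C@@]12O[C@@H]1[C@@H](O)[C@H]1[C@H]3C=C[C@H](C3)[C@H]1[C@H]2O | intermediate
10 | (1S,2R,3S,6R)-1-{[(tert-butyldimethylsilyl)oxy]methyl}-1,2-epoxycyclohex-4-ene-3,6-diol | CC(C)(C)[Si](C)(C)OC[C@@]12O[C@@H]1[C@@H](O)C=C[C@H]2O | intermediate
11 | benzoic acid | OC(=O)c1ccccc1 | starting material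
12 | (1S,2R,3R,6R)-3-benzoyloxy-1-{[(tert-butyldimethylsilyl)oxy]methyl}-1,2-epoxycyclohex-4-en-6-ol | CC(C)(C)[Si](C)(C)OC[C@@]12O[C@@H]1[C@H](OC(=O)c1ccccc1)C=C[C@H]2O | intermediate
13 | (1S,2R,3R,6R)-3-benzoyloxy-1,2-epoxy-1-(hydroxymethyl)cyclohex-4-en-6-ol | OC[C@@]12O[C@@H]1[C@H](OC(=O)c1ccccc1)C=C[C@H]2O | intermediate
14 | acetic acid | CC(=O)O | starting material
15 | (1S,2S,3R,6R)-2-acetoxy-3-benzoyloxy-1-(hydroxymethyl)cyclohex-4-ene-1,6-diol | CC(=O)O[C@H]1[C@H](OC(=O)c2ccccc2)C=C[C@@H](O)[C@@]1(O)CO | intermediate
16 | benzoyl chloride | O=C(Cl)c1ccccc1 | starting material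
17 | (1S,2S,3R,6R)-2-acetoxy-3-benzoyloxy-1-[(benzoyloxy)methyl]cyclohex-4-ene-1,6-diol | CC(=O)O[C@H]1[C@H](OC(=O)c2ccccc2)C=C[C@@H](O)[C@@]1(O)COC(=O)c1ccccc1 | target

Total step count: 10. Longest linear sequence: 10 steps (1 to 17).

**Steps most likely to fail**

Step 3. The two carbonyl oxygens compete for the boron cation, and because the diene is symmetrical, binding at the C6 carbonyl leads to the mirror-image adduct, so enantiomeric purity may be eroded or the sense reversed. The fallback sets out from 4 and 5 and returns at 6. The uncatalysed cycloaddition (CH2Cl2, 0 °C) should give the racemic endo adduct, that is 6 together with the enantiomer of 6 F1. The two are separated by preparative chromatography on a cellulose tris(3,5-dimethylphenylcarbamate) phase, and only 6 is carried on.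

Step 7. Site selectivity may be lost through activation and displacement at the C6 hydroxyl or double esterification. The fallback sets out from 10 and returns at 13.
- HF·pyridine removes the silyl group to give the epoxy triol F2.
- tBu2Si(OSO2CF3)2 with 2,6-lutidine ties the cis-1,3-related O6 and O7 into the cyclic di-tert-butylsilylene F3, leaving O3–H as the only hydroxyl.
- Mitsunobu benzoylation (PPh3, DIAD, BzOH) gives the C3-inverted silylene benzoate F4.
- HF·pyridine releases 13.

Step 9. The new acetyl group may migrate from O2 to the neighbouring free hydroxyls, ester exchange with isopropoxide on titanium may occur, or acetate may attack partly at C1. The fallback sets out from 12 and returns at 15. In 12, O7 is still silylated and no ester can participate. Its oxirane is opened by SN2 attack of acetate without a directing metal (Bu4N+ AcO−, AcOH, toluene, 80 °C). The fully substituted C1 leaves C2 as the only site, and anti attack should give the hydroxy acetate silyl ether F5. HF·pyridine then gives 15.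

Further compounds
F1 | step 3 | (1S,4R,4aS,8aR)-6-{[(tert-butyldimethylsilyl)oxy]methyl}-1,4,4a,8a-tetrahydro-1,4-methanonaphthalene-5,8-dione (enantiomer of 6) | CC(C)(C)[Si](C)(C)OCC1=CC(=O)[C@@H]2[C@@H]3C=C[C@@H](C3)[C@@H]2C1=O
F2 | step 7 | (1S,2R,3S,6R)-1,2-epoxy-1-(hydroxymethyl)cyclohex-4-ene-3,6-diol | OC[C@@]12O[C@@H]1[C@@H](O)C=C[C@H]2O
F3 | step 7 | O6,O7-di-tert-butylsilylene derivative of F2 (3-OH β free, oxirane α) | CC(C)(C)[Si]1(C(C)(C)C)OC[C@@]23O[C@@H]2[C@@H](O)C=C[C@H]3O1
F4 | step 7 | O6,O7-di-tert-butylsilylene 3α-benzoate (C3 inverted, oxirane α) | CC(C)(C)[Si]1(C(C)(C)C)OC[C@@]23O[C@@H]2[C@H](OC(=O)c2ccccc2)C=C[C@H]3O1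
F5 | step 9 | (1S,2S,3R,6R)-2-acetoxy-3-benzoyloxy-1-{[(tert-butyldimethylsilyl)oxy]methyl}cyclohex-4-ene-1,6-diol | CC(=O)O[C@H]1[C@H](OC(=O)c2ccccc2)C=C[C@@H](O)[C@@]1(O)CO[Si](C)(C)C(C)(C)C
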